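The numbers belong to no real substance; the result is computed.

Which vessel ends with the most target, when a trace of catalyst has to turn over the whole charge in 25 h?

common to all: free catalyst 0.2 mol%
- north: substrate 0.10 M; reagent 1.20 equiv; one stirred flow tank at steady state, fed with the mixture as stated, mean residence time 25 h
- south-west: substrate 0.10 M; reagent 1.20 equiv; a closed flask charged with all of it at once and left for 25 h; time 25 h
- north-east: substrate 0.10 M; reagent 1.20 equiv (fed, over 25.0 h); all but reagent at the start; reagent goes in evenly over 25.0 h, the run ends at 25 h; time 25 h
- south-east: substrate 0.10 M (fed, over 25.0 h); reagent 1.20 equiv; all but substrate at the start; substrate goes in evenly over 25.0 h, the run ends at 25 h; time 25 h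

- the set-up with the highest amount of target at the outlet or at the end, in percent of the substrate put in ("none" if the first two lie within 2 percentage points) (north / south-west / north-east / south-east / none)
- amount of target at the outlet or at the end, in percent of the substrate put in, north
- amount of target at the outlet or at the end, in percent of the substrate put in, south-west
- amount of target at the outlet or at the end, in percent of the substrate put in, north-east
- amount of target at the outlet or at the end, in percent of the substrate put in, south-east

- a species is counted by the substrate in it: one side product counts as two
- the stated concentrations are those of everything mixed, before any reaction; amounts are the same in each set-up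
- the feed brings no volume worth counting
- run time (south-west): 25 h

    catalyst intermediate B → free catalyst + target (k1 = 0.014 s⁻¹)
    reagent + free catalyst → catalyst intermediate A (k2 = 0.11 M⁻¹ s⁻¹)
    free catalyst ⇌ dormant form (K3 = 0.67, k3 = 3.7 × 10⁻⁶ s⁻¹)
    substrate + catalyst intermediate A → catalyst intermediate B (k4 = 9.0 M⁻¹ s⁻¹)
    reagent + free catalyst → spent catalyst (k5 = 6.7 × 10⁻⁶ M⁻¹ s⁻¹)
    substrate + target → side product (k6 = 9.2 × 10⁻⁶ M⁻¹ s⁻¹)

I followed one turn of the catalyst in the closed flask, south-west. Free catalyst waited for reagent, a pseudo-first-order capture at 0.0132 s⁻¹ at the charge, and intermediate B broke down at 0.014 s⁻¹. These were comparable, so I added the two waits, 71.4 s and 75.8 s. Intermediate A met substrate far faster, and I dropped that wait.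

With reagent held at its charge, I reckoned that the 2.00 × 10⁻⁴ M of catalyst needed 20.4 h to clear the substrate. With reagent held at the 0.0200 M that remains once substrate is gone, I reckoned 34.2 % conversion in the run. The real reagent falls from the first level towards the second, so the real flask lay between.

Integrating the rate while reagent falls gave a linear term for breakdown and a logarithm for capture. Together they make the clearing time, the time the undisturbed cycle needs for the whole substrate charge: 32.5 h. The same integral put 80.0 % conversion at 21.8 h and 90.0 % at 26.4 h.

The dormant form takes a toll. Its forward step, reckoned with the back step ignored and free catalyst held at its charge, comes to 33.3 % of that catalyst over the run. Counting a free share of 51.5 % and a linear rise, I struck 8.57 %, which left 22.9 h of working time. That lay beyond 21.8 h and short of 26.4 h, so I committed to slightly over 80.0 % of the substrate turned over in south-west. I put south-west first by judgement, not by reckoning: it has substrate and reagent both at full charge from the start.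

The forecast also named south-west, saying “The batch keeps reagent high throughout and wins”. The simulation gave south-west.

| Set-up | Forecast | Simulation |
|---|---|---|
| north | 62.5 % | 62.5 % |
| south-west | 79 % | 79.8 % |
| north-east | 49.5 % | 48.6 % |
| south-east | 75 % | 75.9 % |

South-west's 25 h fell short of its 32.5 h clearing time, and at 25.0 h that flask still held 17.0 % substrate beside 79.8 % target, with 32 % of its reagent left. Those are the readings to watch. In the neighbouring closed flask, at 0.17 M substrate with the same equivalents and loading, the clearing time came to 23.2 h, shorter than the run. That flask ended with 0.11 % of its substrate unbound, 4.18 % side product and 95.7 % target.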